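The readings were generated by integration with constants of no real substance; noise was put on by code.

In molar units the meeting put product and partner on one scale, since the step to product takes one partner for each product.

| flask | substrate | partner | temperature | remark | time |
|---|---|---|---|---|---|
| delta | 0.020 M | 0.018 M | 35 °C | the very flask that is asked about, followed so far |  |
| gamma | 0.030 M | 0.018 M | 30 °C | run made earlier |  |
| flask | 0.020 M | 0.0180 M | 35 °C |  | 80 min |

| run | time / min | product / % |
|---|---|---|
| delta | 4.00 | 25.4 |
| delta | 6.00 | 32.9 |
| delta | 8.00 | 37.8 |
| delta | 15.0 | 54.1 |
| delta | 20.0 | 62.0 |
| delta | 30.0 | 68.2 |
| delta | 50.0 | 73.8 |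
| gamma | 3.00 | 14.3 |
| gamma | 5.00 | 23.4 |
| gamma | 8.00 | 32.0 |
| gamma | 12.0 | 38.7 |
| gamma | 15.0 | 44.1 |
| gamma | 25.0 | 53.2 |
| gamma | 40.0 | 53.3 |

(standard deviation of a reading: 1 percentage point)

- product, in percent of the substrate first charged, at 80 min
- what to do for the largest gain in product; "none" if nothing gains more than 2 percentage points (dawn / dusk / noon / midnight / none)
- product present, with what was taken out counted in, in percent of the substrate first charged, after dusk
- product present, with what was taken out counted in, in percent of the substrate first charged, after noon

- dawn: at 80 min take out 90% of the product then present, then wait 80 min
- dusk: at 80 min raise the temperature by 15 K, then wait 80 min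
- noon: at 80 min add partner, 100% of the amount charged, then wait 80 min
- midnight: change nothing and wait 80 min more

- removed product is counted in
- what was read earlier has a scatter of 1 percentage point, one standard deviation
- steps under discussion: substrate + partner -> product; 2 partner -> homo dimer
- additions bring no volume worth counting

The chair opened with the gamma run. Its last readings stand at 53.2% and 53.3%, which is 0.0160 M of product, less than the substrate charge. With 0.0140 M of substrate unused, she called partner the limiting reagent.

A second member turned to the delta run. He took its last reading, 73.8% at 50.0 min, as 0.0148 M of product and proposed this as the partner budget: the product a partner charge ends up paying for, the remainder going to homo dimer. At this partner charge and temperature, he said, control changes hands where the substrate charge crosses the budget. With the substrate charge above the budget he expected product to end at budget over substrate charge, and with it below the budget he expected product close to the substrate charge.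

A third member objected that the delta readings still rose by 5.6 percentage points over their last interval, and that gamma had paid more from the same partner charge, at a lower temperature and with more substrate.

The reckoning minuted as our own is a range. The flask's substrate charge lies above both budgets, so product at 80 min should lie between 73.8% and 80.0%. Dawn, dusk and midnight add no partner, so they should stay in that range. Noon raises the budget to about 0.0295 M, above the substrate charge, so product should approach the full charge.

The forecast gave 78%, chose noon, and put dusk at 80.5% and noon at 99%, saying: “Heating only finishes the remaining partner”. Its figure for now lies inside our range, while its dusk figure stands above it.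

The flask gave 73.9% at 80 min, 73.9% after dusk and 99.3% after noon, so noon gained most, 25 points.

    substrate + partner → product, rate k1*[substrate]*[partner]^0.5 (k = 0.00947 L⁰·⁵ mol⁻⁰·⁵ s⁻¹, Ea = 47.0 kJ mol⁻¹)
    2 partner → homo dimer (k = 0.0176 L mol⁻¹ s⁻¹, Ea = 72.0 kJ mol⁻¹)
    (constants at 35 °C)

Budget over substrate charge, 73.8%, stands beside the 73.9% of the flask, whose partner was at 1.12% of its charge by 40.0 min and 0% by 80.0 min; dusk brought 0 points. The neighbouring flask has its substrate cut to 0.0050 M, lower than the budget of 0.0148 M, so the reckoning expects product close to its substrate charge. That neighbouring flask gave 97.4% of product at 80.0 min, with 2.6% of its substrate and 19% of its partner charge still there.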